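## Structural features

The target is a sesquineolignan: three C6–C3 units joined head to tail by two alkyl aryl ether (8–O–4′) bonds. Ring A is a 3,4,5-trimethoxyphenyl group carrying the chain C7(OAc)–C8(O–ring B)–C9H3. Ring B is a 2,6-dimethoxyphenoxy unit whose oxygen O4′ is bonded to C8 and whose para carbon C1′ carries C7′H2–C8′(O–ring C)–C9′H3. Ring C is a 2,6-dimethoxyphenoxy unit bonded through O4″ to C8′ and carrying an (E)-prop-1-enyl group para to that oxygen. There are three stereocentres: C7 (S) and C8 (R) are adjacent (erythro), whereas C8′ (R) is separated from them by ring B and cannot be relayed to or from them. C8 and C8′ have the same spatial sense and the same surroundings, each being a CH(CH3) carbon bonded to an aryl oxygen flanked by two methoxy groups. Fragile groups are the electron-rich (E)-propenyl styrene (acid, hydrogenation, electrophilic oxidants), the benzylic acetate at C7 (ionisation, elimination) and, in precursors, any carbonyl next to C8 (epimerisation). The real difficulty is twofold: two hindered secondary-alkyl aryl ethers must be made with defined configuration, and C7 must be oxygenated erythro to C8 while the homologous C7′ stays a methylene. The key step exploits that O4 of ring A is para to C7 (ring A is a methylated syringyl phenol, constitutionally the same as ring B) and that C8 and C8′ are homochiral. With O4 free, C7 can be oxygenated last through a ring A quinone methide, so the ring A and ring B units come from one monomer.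

## Logic of the disconnections

14 to 13: the acetyl C–O bond at the C7 oxygen is cut. The benzylic acetate is the most labile group and is best added last. The gain is small. The forward step must acylate a hindered secondary benzylic hydroxyl without breaking the C7–O bond.

13 to 12: the O4–CH3 bond of ring A is cut. This is the enabling move: ring A becomes a free phenol whose oxygen is para to C7, the same pattern as ring B. The forward step must methylate the phenol in the presence of the C7 hydroxyl and without re-ionising C7.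

12 to 10 (through 11): the C7–O bond is cut and C7 is returned to a methylene. In 10 the ring A unit is identical in constitution and configuration with the ring B unit, the C7/C8 pair is reduced to the single centre C8, and no carbonyl-bearing ring A building block is needed. The forward step must dehydrogenate 10 across O4 and C7 at its only free phenol to give 11, and add an oxygen nucleophile to C7 of 11 from the face that places (7S) next to (8R).

10 to 9 to 8 + 5: after the ring A oxygen is masked again (9), the C8–O4′ bond is cut on the alkyl side. This gives 8 and one copy of 5. The forward step is an SN2 etherification with inversion at a secondary, non-enolisable carbinol by a hindered aryl oxygen, so 5 must be (S).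

8 to 7 to 6 + 5: the C8′–O4″ bond is cut in the same way. This gives 6 and a second copy of 5. The demand is the same, with the propenyl group of 6 left untouched.

5 to 2 + 3 (through 4), and 2 to 1: the aryl–CH2 bond C1–C7 is cut. This gives a commercial aryl bromide and a three-carbon epoxide that brings the stereocentre. The forward step must open 3 only at its CH2 terminus, and the acidic OH of 1 must be masked first.

## Other disconnections considered

Alternative 1: the first plan that comes to mind cuts the C8–O4′ bond with ring A already in place at the ketone level. Forward, Williamson alkylation of 8 with racemic α-bromoketone A1 would give ketone A2, followed by hydride reduction. C8 would be formed without any control next to an enolisable carbonyl, and the fixed C8′ centre is too remote to bias it, so A2 would be a pair of C8 epimers. Curing this needs a resolution or a chiral-pool variant with a separate ring A building block and several extra operations. The chosen plan makes C8 by a stereospecific SN2 at a carbinol that cannot epimerise, using the same monomer that sets C8′.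

Alternative 2: the C1–C7 aryl–carbinol bond is cut. Forward, a ring A arylmagnesium reagent would add to the (R)-α-aryloxy aldehyde A3 (from 8 by etherification with a lactic ester and partial reduction), forming C7 and attaching ring A in one step. Erythro selectivity requires the non-chelated Felkin–Anh mode. The ether oxygen and its two ortho methoxy groups invite magnesium chelation, which would give the threo isomer, and A3 is configurationally labile at C8. The chosen 1,6-addition has no competing chelated pathway, and its two acyclic control elements point the same way.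

Alternative 3: the C8–O4′ bond is cut homolytically, as in biosynthesis. Forward, oxidative cross-coupling of the phenoxyl radical of 8 with the C8-centred radical of 6 would give quinone methide A4, which is then hydrated. This would be the shortest path from 8, but C8 would be created in a radical–radical coupling with no absolute control. Homo-coupling of 6 and of 8 would compete statistically, and the ring A phenol would still need methylation. The chosen plan keeps the second half of this sequence (hydration of a quinone methide) but generates the quinone methide from a precursor in which C8 is already fixed.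

Key step: step 7

Assumption: (E)-2,6-dimethoxy-4-(prop-1-en-1-yl)phenol (6) is taken as a commercial starting material of defined (E) geometry.

## Route

Step 1
Reactants: 1 4-bromo-2,6-dimethoxyphenol
Product: 2 (4-bromo-2,6-dimethoxyphenoxy)(tert-butyl)dimethylsilane
Conditions: TBSCl, imidazole, DMF, rt
Reagents that add atoms: tert-butyldimethylsilyl chloride, CC(C)(C)[Si](C)(C)Cl
Why: Imidazole-promoted silylation of the phenol; the silyl ether masks the acidic OH for the Grignard step and keeps this oxygen from acting as the pronucleophile in the Mitsunobu steps 3 and 5.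

Step 2
Reactants: 2 (4-bromo-2,6-dimethoxyphenoxy)(tert-butyl)dimethylsilane; 3 (S)-2-methyloxirane
Product: 5 (2S)-1-{4-[tert-butyl(dimethyl)silyl]oxy-3,5-dimethoxyphenyl}propan-2-ol, via aryl Grignard reagent 4 (not isolated)
Conditions: Mg, THF, 40 °C; then CuI (10 mol%), 3, −30 to 0 °C; aq NH4Cl
Reagents that add atoms: none
Why: Magnesium insertion gives 4, which under copper catalysis opens the epoxide by SN2 attack at the unsubstituted CH2 carbon (copper-catalysed Grignard epoxide opening); the stereocentre of 3 is not touched, so the carbinol carbon of 5 is (S).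

Step 3
Reactants: 5 (2S)-1-{4-[tert-butyl(dimethyl)silyl]oxy-3,5-dimethoxyphenyl}propan-2-ol; 6 (E)-2,6-dimethoxy-4-(prop-1-en-1-yl)phenol
Product: 7 tert-butyl{4-[(2R)-2-{2,6-dimethoxy-4-[(E)-prop-1-en-1-yl]phenoxy}propyl]-2,6-dimethoxyphenoxy}dimethylsilane
Conditions: PPh3, DIAD, THF, 0 °C to rt
Reagents that add atoms: none
Why: Mitsunobu etherification: the alkoxyphosphonium ion of 5 is displaced by the phenoxide of 6 in an SN2 reaction with inversion, which sets C8′ as (R); the carbinol carbon is not enolisable, so there is no epimerisation path, and the propenyl group is inert.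

Step 4
Reactants: 7 tert-butyl{4-[(2R)-2-{2,6-dimethoxy-4-[(E)-prop-1-en-1-yl]phenoxy}propyl]-2,6-dimethoxyphenoxy}dimethylsilane
Product: 8 4-[(2R)-2-{2,6-dimethoxy-4-[(E)-prop-1-en-1-yl]phenoxy}propyl]-2,6-dimethoxyphenol
Conditions: TBAF, AcOH, THF, 0 °C to rt
Reagents that add atoms: none
Why: Fluoride cleavage of the aryl silyl ether, driven by Si–F bond formation; acetic acid protonates the phenoxide at once, so the electron-rich ring is not left as an air-sensitive anion, and no stereocentre is involved.

Step 5
Reactants: 8 4-[(2R)-2-{2,6-dimethoxy-4-[(E)-prop-1-en-1-yl]phenoxy}propyl]-2,6-dimethoxyphenol; 5 (2S)-1-{4-[tert-butyl(dimethyl)silyl]oxy-3,5-dimethoxyphenyl}propan-2-ol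
Product: 9 tert-butyl{4-[(2R)-2-{4-[(2R)-2-{2,6-dimethoxy-4-[(E)-prop-1-en-1-yl]phenoxy}propyl]-2,6-dimethoxyphenoxy}propyl]-2,6-dimethoxyphenoxy}dimethylsilane
Conditions: PPh3, DIAD, THF, 0 °C to rt
Reagents that add atoms: none
Why: Second Mitsunobu etherification with the same monomer: SN2 inversion at the carbinol carbon of 5 by the phenoxide of 8 sets C8 as (R); C8′ is an unactivated ether carbon and is not affected.

Step 6
Reactants: 9 tert-butyl{4-[(2R)-2-{4-[(2R)-2-{2,6-dimethoxy-4-[(E)-prop-1-en-1-yl]phenoxy}propyl]-2,6-dimethoxyphenoxy}propyl]-2,6-dimethoxyphenoxy}dimethylsilane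
Product: 10 4-[(2R)-2-{4-[(2R)-2-{2,6-dimethoxy-4-[(E)-prop-1-en-1-yl]phenoxy}propyl]-2,6-dimethoxyphenoxy}propyl]-2,6-dimethoxyphenol
Conditions: TBAF, AcOH, THF, 0 °C to rt
Reagents that add atoms: none
Why: Buffered fluoride desilylation as in step 4; it frees the only phenol of the molecule, on ring A, para to C7.

Step 7
Reactants: 10 4-[(2R)-2-{4-[(2R)-2-{2,6-dimethoxy-4-[(E)-prop-1-en-1-yl]phenoxy}propyl]-2,6-dimethoxyphenoxy}propyl]-2,6-dimethoxyphenol
Product: 12 4-[(1S,2R)-1-hydroxy-2-{4-[(2R)-2-{2,6-dimethoxy-4-[(E)-prop-1-en-1-yl]phenoxy}propyl]-2,6-dimethoxyphenoxy}propyl]-2,6-dimethoxyphenol, via quinone methide 11 (not isolated)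
Conditions: Ag2O, CH2Cl2, rt, dark; filter; then THF–H2O, NaH2PO4/H3PO4 buffer (pH 3), 0 °C
Reagents that add atoms: water, O
Why: Ag2O oxidises the only free phenol of 10 (ring A) to its phenoxyl radical, and disproportionation of two such radicals removes the C7–H para to the oxygen, so that quinone methide 11 forms by a net two-electron dehydrogenation; this is the known oxidation of 4-alkyl-2,6-dimethoxyphenols to quinone methides. Site and chemoselectivity come from the substrate: rings B and C are fully etherified, the propenyl group sits on a non-phenolic ring, and C7 is the only benzylic position para to the free oxygen. After removal of the silver, water adds 1,6 to C7 under mild acid catalysis and ring A rearomatises; the closest known reaction type is the hydration of β-aryl ether quinone methides of lignin models, which favours the erythro isomer when the ether ring is a 2,6-dimethoxyphenoxy group, as here. No ring is closed. The new stereocentre C7 is controlled by C8: allylic 1,3-strain with the quinoid C2–H holds the C8–H bond in the plane of the exocyclic C7=C1 bond, which leaves the methyl group on one face and the 2,6-dimethoxyaryloxy group on the other, and water attacks C7 anti to this bulky, electron-withdrawing aryloxy group (Felkin–Anh-type, C–O σ* anti to the forming bond). For (8R) this delivers oxygen to the face that gives (7S), that is the erythro (7S,8R) isomer. The step needs kinetic control, which brief exposure at pH about 3 and 0 °C should secure, because 12 re-ionises at C7 only under stronger acid or base.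

Step 8
Reactants: 12 4-[(1S,2R)-1-hydroxy-2-{4-[(2R)-2-{2,6-dimethoxy-4-[(E)-prop-1-en-1-yl]phenoxy}propyl]-2,6-dimethoxyphenoxy}propyl]-2,6-dimethoxyphenol
Product: 13 (1S,2R)-2-{4-[(2R)-2-{2,6-dimethoxy-4-[(E)-prop-1-en-1-yl]phenoxy}propyl]-2,6-dimethoxyphenoxy}-1-(3,4,5-trimethoxyphenyl)propan-1-ol
Conditions: MeI, K2CO3, acetone, rt
Reagents that add atoms: iodomethane, CI
Why: Williamson O-methylation: carbonate deprotonates only the phenol (pKa about 10) and not the C7 hydroxyl, and the phenoxide is methylated by SN2 at room temperature, where loss of hydroxide from C7 is not expected; once O4 is methylated, ring A can no longer form a quinone methide, so C7 is locked.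

Step 9
Reactants: 13 (1S,2R)-2-{4-[(2R)-2-{2,6-dimethoxy-4-[(E)-prop-1-en-1-yl]phenoxy}propyl]-2,6-dimethoxyphenoxy}-1-(3,4,5-trimethoxyphenyl)propan-1-ol
Product: 14 (1S,2R)-2-{4-[(2R)-2-{2,6-dimethoxy-4-[(E)-prop-1-en-1-yl]phenoxy}propyl]-2,6-dimethoxyphenoxy}-1-(3,4,5-trimethoxyphenyl)propyl acetate
Conditions: Ac2O, pyridine, DMAP (cat.), CH2Cl2, 0 °C to rt
Reagents that add atoms: acetic anhydride, CC(=O)OC(C)=O
Why: DMAP-catalysed acylation of the secondary benzylic alcohol through the N-acetylpyridinium ion; the C7–O bond is not broken, so the (7S) configuration is retained and the target results.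

## Compound list

1 | 4-bromo-2,6-dimethoxyphenol | COc1cc(Br)cc(OC)c1O | starting material
2 | (4-bromo-2,6-dimethoxyphenoxy)(tert-butyl)dimethylsilane | COc1cc(Br)cc(OC)c1O[Si](C)(C)C(C)(C)C | intermediate
3 | (S)-2-methyloxirane | C[C@H]1CO1 | starting material
4 | bromo{4-[tert-butyl(dimethyl)silyl]oxy-3,5-dimethoxyphenyl}magnesium (aryl Grignard reagent) | COc1cc([Mg]Br)cc(OC)c1O[Si](C)(C)C(C)(C)C | intermediate
5 | (2S)-1-{4-[tert-butyl(dimethyl)silyl]oxy-3,5-dimethoxyphenyl}propan-2-ol | C[C@H](O)Cc1cc(OC)c(O[Si](C)(C)C(C)(C)C)c(OC)c1 | intermediate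
6 | (E)-2,6-dimethoxy-4-(prop-1-en-1-yl)phenol | C/C=C/c1cc(OC)c(O)c(OC)c1 | starting material
7 | tert-butyl{4-[(2R)-2-{2,6-dimethoxy-4-[(E)-prop-1-en-1-yl]phenoxy}propyl]-2,6-dimethoxyphenoxy}dimethylsilane | C/C=C/c1cc(OC)c(O[C@H](C)Cc2cc(OC)c(O[Si](C)(C)C(C)(C)C)c(OC)c2)c(OC)c1 | intermediate
8 | 4-[(2R)-2-{2,6-dimethoxy-4-[(E)-prop-1-en-1-yl]phenoxy}propyl]-2,6-dimethoxyphenol | C/C=C/c1cc(OC)c(O[C@H](C)Cc2cc(OC)c(O)c(OC)c2)c(OC)c1 | intermediate
9 | tert-butyl{4-[(2R)-2-{4-[(2R)-2-{2,6-dimethoxy-4-[(E)-prop-1-en-1-yl]phenoxy}propyl]-2,6-dimethoxyphenoxy}propyl]-2,6-dimethoxyphenoxy}dimethylsilane | C/C=C/c1cc(OC)c(O[C@H](C)Cc2cc(OC)c(O[C@H](C)Cc3cc(OC)c(O[Si](C)(C)C(C)(C)C)c(OC)c3)c(OC)c2)c(OC)c1 | intermediate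
10 | 4-[(2R)-2-{4-[(2R)-2-{2,6-dimethoxy-4-[(E)-prop-1-en-1-yl]phenoxy}propyl]-2,6-dimethoxyphenoxy}propyl]-2,6-dimethoxyphenol | C/C=C/c1cc(OC)c(O[C@H](C)Cc2cc(OC)c(O[C@H](C)Cc3cc(OC)c(O)c(OC)c3)c(OC)c2)c(OC)c1 | intermediate
11 | 4-[(2R)-2-{4-[(2R)-2-{2,6-dimethoxy-4-[(E)-prop-1-en-1-yl]phenoxy}propyl]-2,6-dimethoxyphenoxy}propylidene]-2,6-dimethoxycyclohexa-2,5-dien-1-one (quinone methide) | C/C=C/c1cc(OC)c(O[C@H](C)Cc2cc(OC)c(O[C@H](C)C=C3C=C(OC)C(=O)C(OC)=C3)c(OC)c2)c(OC)c1 | intermediate
12 | 4-[(1S,2R)-1-hydroxy-2-{4-[(2R)-2-{2,6-dimethoxy-4-[(E)-prop-1-en-1-yl]phenoxy}propyl]-2,6-dimethoxyphenoxy}propyl]-2,6-dimethoxyphenol | C/C=C/c1cc(OC)c(O[C@H](C)Cc2cc(OC)c(O[C@H](C)[C@@H](O)c3cc(OC)c(O)c(OC)c3)c(OC)c2)c(OC)c1 | intermediate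
13 | (1S,2R)-2-{4-[(2R)-2-{2,6-dimethoxy-4-[(E)-prop-1-en-1-yl]phenoxy}propyl]-2,6-dimethoxyphenoxy}-1-(3,4,5-trimethoxyphenyl)propan-1-ol | C/C=C/c1cc(OC)c(O[C@H](C)Cc2cc(OC)c(O[C@H](C)[C@@H](O)c3cc(OC)c(OC)c(OC)c3)c(OC)c2)c(OC)c1 | intermediate
14 | (1S,2R)-2-{4-[(2R)-2-{2,6-dimethoxy-4-[(E)-prop-1-en-1-yl]phenoxy}propyl]-2,6-dimethoxyphenoxy}-1-(3,4,5-trimethoxyphenyl)propyl acetate | C/C=C/c1cc(OC)c(O[C@H](C)Cc2cc(OC)c(O[C@H](C)[C@@H](OC(C)=O)c3cc(OC)c(OC)c(OC)c3)c(OC)c2)c(OC)c1 | target

## Step count and least certain steps

Total step count: 9. Longest linear sequence: 9 steps (1 to 14; monomer 5 is used in steps 3 and 5).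

Step 7 (key step). The most likely failure is insufficient facial selectivity in the 1,6-addition of water, a small nucleophile guided only by the neighbouring C8. The ratio could also erode by reversible re-ionisation at C7, and material could be lost by tautomerisation of the quinone methide toward ring A or by conjugate addition of not yet oxidised phenol. The fallback brings the C7 oxygen in as a carbonyl together with ring A and sets C7 by chelation-controlled reduction. It sets out from 8. Mitsunobu etherification of 8 with commercial (2S)-2-hydroxy-N-methoxy-N-methylpropanamide (PPh3, DIAD, THF, inversion) should give Weinreb amide F1. Addition of commercial 3,4,5-trimethoxyphenylmagnesium bromide (THF, −20 °C) should give ketone F2 without over-addition. Reduction with Zn(BH4)2 (Et2O, −20 °C) through the five-membered chelate between the carbonyl oxygen and the C8 ether oxygen should deliver hydride to the face that gives the erythro alcohol. The route is rejoined at 13 (steps 5 to 8 are bypassed) and finished by step 9.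

Step 5. The most likely failure is E2 elimination of the activated carbinol of 5, whose benzylic β-hydrogens are acidic, together with sluggish substitution because the phenol of 8 is flanked on both sides and only weakly acidic. The fallback makes the hindered ether bond on an activated, unhindered lactate carbinol and forms the aryl–CH2 bond C1–C7 afterwards. It sets out from 8. Mitsunobu etherification with ethyl (S)-lactate (PPh3, DIAD, THF) should give ester F3 with inversion. LiAlH4 (THF, 0 °C) should give primary alcohol F4. I2, PPh3 and imidazole (CH2Cl2) should give iodide F5. Copper-catalysed coupling of F5 with Grignard reagent 4 (Li2CuCl4 cat., THF, −20 °C) forms the C1–C7 bond and comes back to the route at 9.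

Step 3. The failure mode is the same as in step 5, here with phenol 6: elimination of the activated carbinol competes with a slow SN2 by a hindered phenoxide. The fallback again moves the ether formation to a lactate and makes the aryl–CH2 bond C1′–C7′ last. It sets out from 6. Mitsunobu etherification with ethyl (S)-lactate should give ester F6. LiAlH4 should give primary alcohol F7. I2, PPh3 and imidazole should give iodide F8. Coupling of F8 with Grignard reagent 4 (Li2CuCl4 cat., THF, −20 °C) comes back to the route at 7.

## Further compounds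

F1 | step 7 | (2R)-2-{4-[(2R)-2-{2,6-dimethoxy-4-[(E)-prop-1-en-1-yl]phenoxy}propyl]-2,6-dimethoxyphenoxy}-N-methoxy-N-methylpropanamide | C/C=C/c1cc(OC)c(O[C@H](C)Cc2cc(OC)c(O[C@H](C)C(=O)N(C)OC)c(OC)c2)c(OC)c1
F2 | step 7 | (2R)-2-{4-[(2R)-2-{2,6-dimethoxy-4-[(E)-prop-1-en-1-yl]phenoxy}propyl]-2,6-dimethoxyphenoxy}-1-(3,4,5-trimethoxyphenyl)propan-1-one | C/C=C/c1cc(OC)c(O[C@H](C)Cc2cc(OC)c(O[C@H](C)C(=O)c3cc(OC)c(OC)c(OC)c3)c(OC)c2)c(OC)c1
F3 | step 5 | ethyl (2R)-2-{4-[(2R)-2-{2,6-dimethoxy-4-[(E)-prop-1-en-1-yl]phenoxy}propyl]-2,6-dimethoxyphenoxy}propanoate | C/C=C/c1cc(OC)c(O[C@H](C)Cc2cc(OC)c(O[C@H](C)C(=O)OCC)c(OC)c2)c(OC)c1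
F4 | step 5 | (2R)-2-{4-[(2R)-2-{2,6-dimethoxy-4-[(E)-prop-1-en-1-yl]phenoxy}propyl]-2,6-dimethoxyphenoxy}propan-1-ol | C/C=C/c1cc(OC)c(O[C@H](C)Cc2cc(OC)c(O[C@H](C)CO)c(OC)c2)c(OC)c1
F5 | step 5 | 2-{[(2R)-1-iodopropan-2-yl]oxy}-1,3-dimethoxy-5-[(2R)-2-{2,6-dimethoxy-4-[(E)-prop-1-en-1-yl]phenoxy}propyl]benzene | C/C=C/c1cc(OC)c(O[C@H](C)Cc2cc(OC)c(O[C@H](C)CI)c(OC)c2)c(OC)c1
F6 | step 3 | ethyl (2R)-2-{2,6-dimethoxy-4-[(E)-prop-1-en-1-yl]phenoxy}propanoate | C/C=C/c1cc(OC)c(O[C@H](C)C(=O)OCC)c(OC)c1
F7 | step 3 | (2R)-2-{2,6-dimethoxy-4-[(E)-prop-1-en-1-yl]phenoxy}propan-1-ol | C/C=C/c1cc(OC)c(O[C@H](C)CO)c(OC)c1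
F8 | step 3 | 2-{[(2R)-1-iodopropan-2-yl]oxy}-1,3-dimethoxy-5-[(E)-prop-1-en-1-yl]benzene | C/C=C/c1cc(OC)c(O[C@H](C)CI)c(OC)c1
A1 | alternative 1 | 2-bromo-1-(3,4,5-trimethoxyphenyl)propan-1-one (racemic) | CC(Br)C(=O)c1cc(OC)c(OC)c(OC)c1
A2 | alternative 1 | 2-{4-[(2R)-2-{2,6-dimethoxy-4-[(E)-prop-1-en-1-yl]phenoxy}propyl]-2,6-dimethoxyphenoxy}-1-(3,4,5-trimethoxyphenyl)propan-1-one (both C8 epimers) | C/C=C/c1cc(OC)c(O[C@H](C)Cc2cc(OC)c(OC(C)C(=O)c3cc(OC)c(OC)c(OC)c3)c(OC)c2)c(OC)c1
A3 | alternative 2 | (2R)-2-{4-[(2R)-2-{2,6-dimethoxy-4-[(E)-prop-1-en-1-yl]phenoxy}propyl]-2,6-dimethoxyphenoxy}propanal | C/C=C/c1cc(OC)c(O[C@H](C)Cc2cc(OC)c(O[C@H](C)C=O)c(OC)c2)c(OC)c1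
A4 | alternative 3 | 4-[2-{4-[(2R)-2-{2,6-dimethoxy-4-[(E)-prop-1-en-1-yl]phenoxy}propyl]-2,6-dimethoxyphenoxy}propylidene]-2,6-dimethoxycyclohexa-2,5-dien-1-one (both C8 epimers) | C/C=C/c1cc(OC)c(O[C@H](C)Cc2cc(OC)c(OC(C)C=C3C=C(OC)C(=O)C(OC)=C3)c(OC)c2)c(OC)c1
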